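**Retrosynthetic overview**

Numbering: ring C1H=C10(C14H3)–C9(=O)–C8H2–C7–C6H2–C5H–C4(C15H2OAc)–C3H2–C2H2; fused oxirane C4–O–C5; spiro oxirane C7–O–C11, with C11 carrying C13H3 and C12H2OAc.
Target ⇐ C9 carbinol oxidation and acetylation ⇐ two reagent-controlled Katsuki–Sharpless epoxidations of a cyclodecatriene (C12–OH directs C7=C11 with L-(+)-tartrate; C15–OH directs C4=C5 with D-(−)-tartrate).
Ten-membered ring ⇐ closure of the C4–C5 bond by intramolecular Horner–Wadsworth–Emmons olefination. Enabling feature: C4 bears C15, which as an ester makes C4 a phosphonate carbanion; O12 and C6 are cis on C7=C11, so O12 and C5 fit a six-membered lactol (masked C5 aldehyde); both endocyclic olefins (C1=C10, C4=C5) are cis within the ring, which is the geometry a cyclodecene closure and an E-enoate share.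
Seco chain ⇐ Nozaki–Hiyama–Kishi coupling at C9–C10 of a Z-alkenyl iodide/phosphonate (C1–C4, C10, C14, C15) with a pyranylacetaldehyde (C5–C9, C11–C13) ⇐ achiral diallyl allylic alcohol, whose double oxidative cleavage and lactolization tell the two arms apart and fix the C7=C11 geometry.
Ring order: dihydropyran lactol (temporary) → ten-membered carbocycle (C4–C5, with loss of the lactol ring) → spiro oxirane (C7–C11) → fused oxirane (C4–C5).

Key step: step 12

Remark: C9 (a silylated carbinol from step 9 until it becomes the ketone in step 18), the phosphonate carbon C4 and the lactol carbon C5 are left uncontrolled; they are carried as mixtures and all three cease to be stereocentres before the target is reached.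

**Route**

Step 1
Reactants: 1 prop-2-yn-1-ol; 2 3-bromoprop-1-ene (allyl bromide)
Product: 3 hex-5-en-2-yn-1-ol
Conditions: CuI (10 mol %), K2CO3, DMF, rt
Reagents that add atoms: none
Why: Copper-catalysed coupling of a terminal alkyne with an allylic halide (through the copper acetylide formed with carbonate) should give the skipped enyne, the carbonate being too weak to form the alkoxide and cause O-allylation.

Step 2
Reactants: 3 hex-5-en-2-yn-1-ol; 2 3-bromoprop-1-ene
Product: 5 2-methyl-3-(prop-2-en-1-yl)hexa-2,5-dien-1-ol, via alkenylmagnesium alkoxide 4 (not isolated)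
Conditions: MeMgBr (3.5 equiv), CuI (10 mol %), THF, −10 °C → rt; then 2, −20 °C → rt; aq. NH4Cl
Reagents that add atoms: methylmagnesium bromide, C[Mg]Br
Why: Copper-catalysed anti-carbomagnesiation of the propargylic magnesium alkoxide puts CH3 on the carbon next to CH2O and magnesium on the distal carbon in a five-membered chelate, and the alkenylmagnesium is then allylated under the same copper catalysis; since that carbon ends with two identical allyl groups there is no olefin geometry to control.

Step 3
Reactants: 5 2-methyl-3-(prop-2-en-1-yl)hexa-2,5-dien-1-ol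
Product: 8 2-(2-hydroxy-5-methyl-3,6-dihydro-2H-pyran-4-yl)acetaldehyde, via pentaol 6 (not isolated), via hydroxy dialdehyde 7 (not isolated)
Conditions: OsO4 (2 mol %), NaIO4 (4.5 equiv), 2,6-lutidine, 1,4-dioxane/H2O (3:1), rt
Reagents that add atoms: sodium periodate, [Na+].[O-]I(=O)(=O)=O (stoichiometric source of the two aldehyde oxygens, passed on by the OsO4 catalyst, O=[Os](=O)(=O)=O)
Why: Lemieux–Johnson oxidation should take the two monosubstituted olefins in preference to the hindered tetrasubstituted one, and of the two identical formylmethyl arms only the one cis to CH2OH can close a six-membered lactol, which differentiates the arms and fixes the C7=C11 geometry for the whole route (C12 cis to C6).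

Step 4
Reactants: 8 2-(2-hydroxy-5-methyl-3,6-dihydro-2H-pyran-4-yl)acetaldehyde
Product: 9 2-{2-[(tert-butyldimethylsilyl)oxy]-5-methyl-3,6-dihydro-2H-pyran-4-yl}acetaldehyde
Conditions: TBSCl, imidazole, CH2Cl2, 0 °C
Reagents that add atoms: tert-butyldimethylsilyl chloride, CC(C)(C)[Si](C)(C)Cl
Why: Silylation of the lactol hydroxyl gives the anomeric silyl acetal and leaves the free C9 aldehyde as the only electrophile for the fragment coupling.

Step 5
Reactants: 10 3-[(tert-butyldimethylsilyl)oxy]propanal
Product: 11 tert-butyl{[(3Z)-4-iodopent-3-en-1-yl]oxy}dimethylsilane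
Conditions: EtPPh3I, n-BuLi, THF, 0 °C; I2, −78 °C; NaN(SiMe3)2, −78 °C; then 10, −78 → −20 °C
Reagents that add atoms: ethyltriphenylphosphonium iodide, CC[P+](c1ccccc1)(c1ccccc1)c1ccccc1.[I-]; iodine, II
Why: Stork–Zhao-type Wittig olefination with the α-iodo ylide is kinetically Z-selective at low temperature (iodine cis to the chain), which sets the C1=C10 geometry.

Step 6
Reactants: 11 tert-butyl{[(3Z)-4-iodopent-3-en-1-yl]oxy}dimethylsilane
Product: 12 (3Z)-4-iodopent-3-en-1-ol
Conditions: TBAF, THF, 0 °C → rt
Reagents that add atoms: none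
Why: Fluoride cleavage of the primary silyl ether leaves the alkenyl iodide untouched.

Step 7
Reactants: 12 (3Z)-4-iodopent-3-en-1-ol
Product: 13 (2Z)-2,5-diiodopent-2-ene
Conditions: I2, PPh3, imidazole, CH2Cl2, 0 °C → rt
Reagents that add atoms: iodine, II
Why: Appel-type iodination converts the primary alcohol into the iodide by SN2 displacement of the oxyphosphonium group without affecting the alkenyl iodide.

Step 8
Reactants: 13 (2Z)-2,5-diiodopent-2-ene; 14 triethyl phosphonoacetate
Product: 16 ethyl (5Z)-2-(diethoxyphosphoryl)-6-iodohept-5-enoate, via sodium phosphonoacetate 15 (not isolated)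
Conditions: 14 (1.5 equiv), NaH, THF, 0 °C; then 13, DMSO, 50 °C
Reagents that add atoms: none
Why: SN2 C-alkylation of the soft phosphonoacetate carbanion by the primary iodide (the alkenyl iodide cannot react), with an excess of 14 to suppress dialkylation.

Step 9
Reactants: 9 2-{2-[(tert-butyldimethylsilyl)oxy]-5-methyl-3,6-dihydro-2H-pyran-4-yl}acetaldehyde; 16 ethyl (5Z)-2-(diethoxyphosphoryl)-6-iodohept-5-enoate
Product: 18 ethyl (5Z)-8-{2-[(tert-butyldimethylsilyl)oxy]-5-methyl-3,6-dihydro-2H-pyran-4-yl}-2-(diethoxyphosphoryl)-7-hydroxy-6-methyloct-5-enoate, via alkenylchromium dichloride 17 (not isolated)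
Conditions: CrCl2 (5 equiv), NiCl2 (2 mol %), DMSO/THF, rt
Reagents that add atoms: none
Why: Nozaki–Hiyama–Kishi coupling (nickel-catalysed activation of the alkenyl iodide, transmetalation to trivalent chromium, chemoselective addition to the aldehyde with retention of the trisubstituted olefin geometry) forms the C9–C10 bond under neutral conditions that should spare the acidic phosphonate, the ester, the silyl acetal and the β,γ-unsaturated aldehyde; C9 forms as both epimers, which is of no consequence.

Step 10
Reactants: 18 ethyl (5Z)-8-{2-[(tert-butyldimethylsilyl)oxy]-5-methyl-3,6-dihydro-2H-pyran-4-yl}-2-(diethoxyphosphoryl)-7-hydroxy-6-methyloct-5-enoate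
Product: 19 7-O-tert-butyldimethylsilyl ether of 18
Conditions: TBSCl, imidazole, DMF, rt
Reagents that add atoms: tert-butyldimethylsilyl chloride, CC(C)(C)[Si](C)(C)Cl
Why: Standard silylation of the secondary allylic alcohol; C9 must stay masked so that neither later epoxidation meets a second allylic alcohol.

Step 11
Reactants: 19 7-O-tert-butyldimethylsilyl ether of 18
Product: 20 ethyl (5Z)-7-[(tert-butyldimethylsilyl)oxy]-2-(diethoxyphosphoryl)-8-(2-hydroxy-5-methyl-3,6-dihydro-2H-pyran-4-yl)-6-methyloct-5-enoate
Conditions: TBAF (1.05 equiv), AcOH (1.5 equiv), THF, −20 °C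
Reagents that add atoms: none
Why: The anomeric silyl acetal is far more fluoride-labile than the secondary silyl ether (the lactolate is the better leaving group), and the acetic acid buffer keeps the phosphonoacetate protonated so that no olefination starts at preparative concentration.

Step 12
Reactants: 20 ethyl (5Z)-7-[(tert-butyldimethylsilyl)oxy]-2-(diethoxyphosphoryl)-8-(2-hydroxy-5-methyl-3,6-dihydro-2H-pyran-4-yl)-6-methyloct-5-enoate
Product: 22 ethyl (1E,4E,7Z)-6-[(tert-butyldimethylsilyl)oxy]-4-(1-hydroxypropan-2-ylidene)-7-methylcyclodeca-1,7-diene-1-carboxylate, via hydroxy aldehyde 21 (not isolated)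
Conditions: LiCl (20 equiv), DBU (5 equiv), MeCN, 20 added over 12 h to 1 mM final concentration, rt
Reagents that add atoms: none
Why: DBU/LiCl opens lactol 20 to hydroxy aldehyde 21 and deprotonates the lithium-chelated phosphonoacetate; the C4 carbanion adds to the C5 aldehyde and syn-elimination of lithium diethyl phosphate from the oxaphosphetane forms the C4–C5 bond as a C=C bond. The closest known reaction type is the intramolecular Horner–Wadsworth–Emmons macrocyclization under Masamune–Roush conditions, together with the use of lactols as masked hydroxy aldehydes in olefinations. The ten-membered carbocycle closes by intramolecular carbonyl addition (10-exo-trig at the aldehyde) followed by elimination, and the temporary six-membered lactol ring is given up in the same operation. No stereocentre is created; the E-enoate geometry that α-alkyl phosphonoacetates deliver (ester trans to C6) is the ring-cis geometry that a cyclodecene closure prefers, so reagent preference and ring strain point the same way. The selectivity needed is cyclization over oligomerization and over base-induced migration of the β,γ-olefin of the aldehyde; high dilution with slow addition, five sp2 ring atoms that lower transannular strain, and the lactol, which keeps the stationary concentration of free aldehyde low, should secure it. The step also frees the C12 allylic alcohol that directs the next epoxidation.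

Step 13
Reactants: 22 ethyl (1E,4E,7Z)-6-[(tert-butyldimethylsilyl)oxy]-4-(1-hydroxypropan-2-ylidene)-7-methylcyclodeca-1,7-diene-1-carboxylate
Product: 23 spiro-epoxy alcohol, the (7S,11S)-7,11-epoxide of 22
Conditions: Ti(OiPr)4 (20 mol %), L-(+)-diisopropyl tartrate (24 mol %), t-BuOOH (2 equiv), 4 Å molecular sieves, CH2Cl2, −20 °C
Reagents that add atoms: tert-butyl hydroperoxide, CC(C)(C)OO
Why: Katsuki–Sharpless asymmetric epoxidation: only the C12 allylic alcohol can bind titanium, so only C7=C11 is epoxidized, and L-(+)-tartrate, which makes the carbinol-bearing olefin carbon S in this substitution pattern, should set C11 (S) and C7 (S) together in one syn addition under reagent control.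

Step 14
Reactants: 23 spiro-epoxy alcohol
Product: 24 epoxy diol (23 with the C15 ester reduced to CH2OH)
Conditions: i-Bu2AlH (4 equiv), CH2Cl2, −78 °C
Reagents that add atoms: none
Why: 1,2-Reduction of the conjugated ester to the allylic alcohol at −78 °C, a temperature at which the fully substituted epoxide and the silyl ether should not be attacked.

Step 15
Reactants: 24 epoxy diol
Product: 25 bis-epoxy diol (4R,5R,7S,11S)
Conditions: Ti(OiPr)4 (20 mol %), D-(−)-diisopropyl tartrate (24 mol %), t-BuOOH (2 equiv), 4 Å molecular sieves, CH2Cl2, −20 °C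
Reagents that add atoms: tert-butyl hydroperoxide, CC(C)(C)OO
Why: Second Katsuki–Sharpless epoxidation, now directed by the C15 alcohol onto the 2,3-disubstituted allylic olefin C4=C5; D-(−)-tartrate should make C4 R and, by syn addition to the ring-cis olefin, C5 R with the cis-fused oxirane.

Step 16
Reactants: 25 bis-epoxy diol
Product: 26 12,15-diacetate of 25
Conditions: Ac2O, pyridine, DMAP (cat.), CH2Cl2, 0 °C
Reagents that add atoms: acetic anhydride, CC(=O)OC(C)=O
Why: Acylation of both primary alcohols under nucleophilic catalysis, with no base strong enough to cause epoxide migration.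

Step 17
Reactants: 26 12,15-diacetate of 25
Product: 27 C9 alcohol (desilylated 26)
Conditions: TBAF, AcOH, THF, 0 °C → rt
Reagents that add atoms: none
Why: Buffered fluoride removes the secondary silyl ether, the acetic acid suppressing alkoxide-driven acetyl transfer and epoxide opening.

Step 18
Reactants: 27 C9 alcohol
Product: 28 target, (4R,5R,7S,11S,1(10)Z)-12,15-diacetoxy-4,5:7,11-diepoxygermacr-1(10)-en-9-one
Conditions: Dess–Martin periodinane, pyridine, CH2Cl2, 0 °C → rt
Reagents that add atoms: none
Why: Dess–Martin oxidation of the allylic alcohol under pyridine buffering should give the Z-enone without acid or base that could open the β,γ-epoxy ketone; both C9 epimers converge on the single target.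

**Compound list**

1 | prop-2-yn-1-ol | C#CCO | starting material
2 | 3-bromoprop-1-ene (allyl bromide) | C=CCBr | starting material
3 | hex-5-en-2-yn-1-ol | C=CCC#CCO | intermediate
4 | bromomagnesium 3-(bromomagnesio)-2-methylhexa-2,5-dien-1-olate (magnesium on C3 cis to CH2O) | C=CC/C([Mg]Br)=C(\C)CO[Mg]Br | intermediate
5 | 2-methyl-3-(prop-2-en-1-yl)hexa-2,5-dien-1-ol (achiral, two identical allyl groups on C3) | C=CCC(CC=C)=C(C)CO | intermediate
6 | 3-(2,3-dihydroxypropyl)-2-methylhex-2-ene-1,5,6-triol (pentaol, stereoisomer mixture) | OCC(O)CC(CC(O)CO)=C(C)CO | intermediate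
7 | 3-(1-hydroxypropan-2-ylidene)pentanedial | O=CCC(CC=O)=C(C)CO | intermediate
8 | 2-(2-hydroxy-5-methyl-3,6-dihydro-2H-pyran-4-yl)acetaldehyde (racemic lactol) | O=CCC1=C(C)COC(O)C1 | intermediate
9 | 2-{2-[(tert-butyldimethylsilyl)oxy]-5-methyl-3,6-dihydro-2H-pyran-4-yl}acetaldehyde (racemic) | O=CCC1=C(C)COC(O[Si](C)(C)C(C)(C)C)C1 | intermediate
10 | 3-[(tert-butyldimethylsilyl)oxy]propanal | O=CCCO[Si](C)(C)C(C)(C)C | starting material
11 | tert-butyl{[(3Z)-4-iodopent-3-en-1-yl]oxy}dimethylsilane | C/C(I)=C/CCO[Si](C)(C)C(C)(C)C | intermediate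
12 | (3Z)-4-iodopent-3-en-1-ol | C/C(I)=C/CCO | intermediate
13 | (2Z)-2,5-diiodopent-2-ene | C/C(I)=C/CCI | intermediate
14 | triethyl phosphonoacetate | CCOC(=O)CP(=O)(OCC)OCC | starting material
15 | sodium salt of 14 (phosphonate-stabilised carbanion) | [Na+].CCOC(=O)[CH-]P(=O)(OCC)OCC | intermediate
16 | ethyl (5Z)-2-(diethoxyphosphoryl)-6-iodohept-5-enoate (racemic) | CCOC(=O)C(CC/C=C(/C)I)P(=O)(OCC)OCC | intermediate
17 | alkenylchromium dichloride from 16 (trivalent chromium in place of iodine, Z retained) | CCOC(=O)C(CC/C=C(/C)[Cr](Cl)Cl)P(=O)(OCC)OCC | intermediate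
18 | ethyl (5Z)-8-{2-[(tert-butyldimethylsilyl)oxy]-5-methyl-3,6-dihydro-2H-pyran-4-yl}-2-(diethoxyphosphoryl)-7-hydroxy-6-methyloct-5-enoate (diastereomer mixture) | CCOC(=O)C(CC/C=C(/C)C(O)CC1=C(C)COC(O[Si](C)(C)C(C)(C)C)C1)P(=O)(OCC)OCC | intermediate
19 | 7-O-tert-butyldimethylsilyl ether of 18 (diastereomer mixture) | CCOC(=O)C(CC/C=C(/C)C(O[Si](C)(C)C(C)(C)C)CC1=C(C)COC(O[Si](C)(C)C(C)(C)C)C1)P(=O)(OCC)OCC | intermediate
20 | ethyl (5Z)-7-[(tert-butyldimethylsilyl)oxy]-2-(diethoxyphosphoryl)-8-(2-hydroxy-5-methyl-3,6-dihydro-2H-pyran-4-yl)-6-methyloct-5-enoate (lactol, diastereomer mixture) | CCOC(=O)C(CC/C=C(/C)C(O[Si](C)(C)C(C)(C)C)CC1=C(C)COC(O)C1)P(=O)(OCC)OCC | intermediate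
21 | ethyl (5Z,9Z)-7-[(tert-butyldimethylsilyl)oxy]-2-(diethoxyphosphoryl)-11-hydroxy-6,10-dimethyl-9-(2-oxoethyl)undeca-5,9-dienoate (open-chain tautomer of 20) | CCOC(=O)C(CC/C=C(/C)C(O[Si](C)(C)C(C)(C)C)C/C(CC=O)=C(\C)CO)P(=O)(OCC)OCC | intermediate
22 | ethyl (1E,4E,7Z)-6-[(tert-butyldimethylsilyl)oxy]-4-(1-hydroxypropan-2-ylidene)-7-methylcyclodeca-1,7-diene-1-carboxylate (racemic at C9; ester trans to C6, C12 cis to C6, C9 cis to C2) | CCOC(=O)/C1=C/C/C(=C(/C)CO)CC(O[Si](C)(C)C(C)(C)C)/C(C)=C\CC1 | intermediate
23 | spiro-epoxy alcohol, the (7S,11S)-7,11-epoxide of 22 (both C9 epimers) | CCOC(=O)/C1=C/C[C@]2(O[C@@]2(C)CO)CC(O[Si](C)(C)C(C)(C)C)/C(C)=C\CC1 | intermediate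
24 | epoxy diol, 23 with CH2OH (C15) in place of the ester (both C9 epimers) | OC/C1=C/C[C@]2(O[C@@]2(C)CO)CC(O[Si](C)(C)C(C)(C)C)/C(C)=C\CC1 | intermediate
25 | bis-epoxy diol (4R,5R,7S,11S), C9 silyl ether (both C9 epimers) | OC[C@]12CC/C=C(/C)C(O[Si](C)(C)C(C)(C)C)C[C@]3(C[C@H]1O2)O[C@@]3(C)CO | intermediate
26 | 12,15-diacetate of 25 | CC(=O)OC[C@]12CC/C=C(/C)C(O[Si](C)(C)C(C)(C)C)C[C@]3(C[C@H]1O2)O[C@@]3(C)COC(C)=O | intermediate
27 | C9 alcohol, desilylated 26 (both C9 epimers) | CC(=O)OC[C@]12CC/C=C(/C)C(O)C[C@]3(C[C@H]1O2)O[C@@]3(C)COC(C)=O | intermediate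
28 | (4R,5R,7S,11S,1(10)Z)-12,15-diacetoxy-4,5:7,11-diepoxygermacr-1(10)-en-9-one | CC(=O)OC[C@]12CC/C=C(/C)C(=O)C[C@]3(C[C@H]1O2)O[C@@]3(C)COC(C)=O | target

**Summary**

Total step count: 18.
Longest linear sequence: 14 steps (steps 1–4, then 9–18; the branch through steps 5–8 is equally long).

**Steps most likely to fail**

Step 12. Ring closure may lose to intermolecular olefination because the ten-membered transition state is strained. The base may also move the C7=C11 double bond of the unmasked β,γ-unsaturated aldehyde into conjugation, or the freed C12 alkoxide may add back to the new enoate. The fallback replaces the base-generated phosphonate carbanion by a preformed neutral phosphorane and changes the order of assembly; it sets out from 9 and 13 and returns at 22. Nozaki–Hiyama–Kishi coupling of 9 with the alkenyl iodide of 13 (the primary iodide is inert to CrCl2/NiCl2) should give (3Z)-1-{2-[(tert-butyldimethylsilyl)oxy]-5-methyl-3,6-dihydro-2H-pyran-4-yl}-6-iodo-3-methylhex-3-en-2-ol F1. Silylation (TBSCl, imidazole) gives its silyl ether F2. Heating F2 with two equivalents of ethyl (triphenylphosphoranylidene)acetate in MeCN (the second equivalent acting as base) gives the α-alkylated stabilised ylide F3. Buffered fluoride (TBAF, AcOH, −20 °C) unmasks the lactol ylide F4. Heating F4 in dilute toluene at 90 °C should close the C4–C5 bond by a base-free intramolecular Wittig reaction and deliver 22.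

Step 13. Titanium turnover may be slow at the fully substituted allylic alcohol inside the macrocycle, facial selectivity may erode (one C9 epimer may be mismatched), and the titanium alkoxide may open the tetrasubstituted epoxy alcohol. The fallback leaves the titanium–tartrate system for vanadium-catalysed asymmetric epoxidation with a chiral C2-symmetric bishydroxamic acid ligand (VO(OiPr)3, cumene hydroperoxide, toluene, 0 °C). This is a monomeric, less Lewis-acidic catalyst class known for hindered and fully substituted allylic alcohols; the ligand enantiomer that delivers oxygen to the same face would have to be chosen. It sets out from 22 and returns at 23 and makes no new compound (F0).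

Step 2. Carbomagnesiation of the internal alkynol may stall, or the chelated alkenylmagnesium may be protonated on work-up instead of being allylated, while allyl bromide is consumed by excess Grignard reagent. The fallback separates the two bond formations; it sets out from 3 and returns at 5. The same copper-catalysed methylmagnesiation, quenched with iodine, gives (2Z)-3-iodo-2-methylhexa-2,5-dien-1-ol F5. Stille coupling of F5 with allyltributylstannane (Pd(PPh3)4, CuI, DMF) then installs the second allyl group and gives 5.

**Further compounds**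

F1 | step 12 | (3Z)-1-{2-[(tert-butyldimethylsilyl)oxy]-5-methyl-3,6-dihydro-2H-pyran-4-yl}-6-iodo-3-methylhex-3-en-2-ol | ICC/C=C(/C)C(O)CC1=C(C)COC(O[Si](C)(C)C(C)(C)C)C1
F2 | step 12 | 2-O-tert-butyldimethylsilyl ether of F1 | ICC/C=C(/C)C(O[Si](C)(C)C(C)(C)C)CC1=C(C)COC(O[Si](C)(C)C(C)(C)C)C1
F3 | step 12 | ethyl (5Z)-7-[(tert-butyldimethylsilyl)oxy]-8-{2-[(tert-butyldimethylsilyl)oxy]-5-methyl-3,6-dihydro-2H-pyran-4-yl}-6-methyl-2-(triphenylphosphoranylidene)oct-5-enoate | CCOC(=O)C(CC/C=C(/C)C(O[Si](C)(C)C(C)(C)C)CC1=C(C)COC(O[Si](C)(C)C(C)(C)C)C1)=P(c1ccccc1)(c1ccccc1)c1ccccc1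
F4 | step 12 | ethyl (5Z)-7-[(tert-butyldimethylsilyl)oxy]-8-(2-hydroxy-5-methyl-3,6-dihydro-2H-pyran-4-yl)-6-methyl-2-(triphenylphosphoranylidene)oct-5-enoate | CCOC(=O)C(CC/C=C(/C)C(O[Si](C)(C)C(C)(C)C)CC1=C(C)COC(O)C1)=P(c1ccccc1)(c1ccccc1)c1ccccc1
F5 | step 2 | (2Z)-3-iodo-2-methylhexa-2,5-dien-1-ol | C=CC/C(I)=C(\C)CO
F0 | step 13 | none | none
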